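## Retrosynthetic overview

1. The target ⇐ fluoride removal of three aryl TIPS ethers from the protected macrocycle.
2. The 22-membered ring is closed last, by ring-closing metathesis at the C8′=C9′ (E) alkene of an acyclic diene.
3. Key bond C1′–aryl (ring B), made together with the (R)-carbinol: sparteine-complexed α-lithiated nonenyl carbamate (an α-oxy carbanion, reversed polarity at C1′) + ring B aryl pinacol boronate, 1,2-metallate shift, oxidation.
4. Aryl boronate ⇐ Negishi alkylation of the ring A bromide ⇐ Ir C–H borylation of ring B ⇐ OMe→OTIPS exchange ⇐ Ullmann diaryl ether from 2,6-dimethoxyphenol and 1,3-dibromo-5-methoxybenzene.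
5. Ring order: both benzene rings are bought; the diaryl ether is made first, the macrocycle last.

Assumption: the stereocentre in the given SMILES is (R); C1′–C14′ count the chain from the carbinol carbon to ring A (the mono-hydroxy ring), and ring B is the dihydroxy ring.

## Route

Step 1
Reactants: 1 non-8-en-1-ol
Product: 2 non-8-en-1-yl N,N-di(propan-2-yl)carbamate
Conditions: i-Pr2NCOCl (1.2 equiv), Et3N (1.5 equiv), CH2Cl2, reflux, 24 h
Reagents that add atoms: N,N-di(propan-2-yl)carbamoyl chloride, CC(C)N(C(C)C)C(=O)Cl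
Why: O-carbamoylation of a primary alcohol installs the Hoppe directing and leaving group needed for α-lithiation.

Step 2
Reactants: 3 2,6-dimethoxyphenol; 4 1,3-dibromo-5-methoxybenzene (3 equiv)
Product: 5 2-(3-bromo-5-methoxyphenoxy)-1,3-dimethoxybenzene
Conditions: CuI (10 mol %), picolinic acid (20 mol %), K3PO4 (2 equiv), DMSO, 90 °C, 24 h
Reagents that add atoms: none
Why: Ullmann-type copper-catalysed O-arylation with picolinic acid accepts 2,6-disubstituted phenols, and the threefold excess of the symmetrical dibromide keeps the second C–Br bond of 5 from reacting.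

Step 3
Reactants: 5 2-(3-bromo-5-methoxyphenoxy)-1,3-dimethoxybenzene
Product: 6 2-(3-bromo-5-hydroxyphenoxy)benzene-1,3-diol
Conditions: BBr3 (6 equiv), CH2Cl2, −78 °C → rt; H2O quench
Reagents that add atoms: none
Why: BBr3 ether cleavage (boron complexation, then bromide attack at methyl) removes all three O-methyl groups while the diaryl ether and the aryl bromide are inert.

Step 4
Reactants: 6 2-(3-bromo-5-hydroxyphenoxy)benzene-1,3-diol
Product: 7 1-bromo-3-[2,6-bis(triisopropylsilyloxy)phenoxy]-5-(triisopropylsilyloxy)benzene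
Conditions: TIPSCl (3.6 equiv), imidazole (8 equiv), DMF, 50 °C
Reagents that add atoms: chlorotri(propan-2-yl)silane, CC(C)[Si](Cl)(C(C)C)C(C)C
Why: Phenol silylation; aryl TIPS ethers survive the organozinc, boronate and brief alkaline peroxide conditions ahead, yet fall to fluoride at the end without touching a benzylic alcohol or an alkene.

Step 5
Reactants: 7 1-bromo-3-[2,6-bis(triisopropylsilyloxy)phenoxy]-5-(triisopropylsilyloxy)benzene
Product: 8 2-{4-[3-bromo-5-(triisopropylsilyloxy)phenoxy]-3,5-bis(triisopropylsilyloxy)phenyl}-4,4,5,5-tetramethyl-1,3,2-dioxaborolane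
Conditions: [Ir(cod)(OMe)]2 (2.5 mol %), dtbpy (5 mol %), B2pin2 (1.0 equiv), THF, 80 °C
Reagents that add atoms: bis(pinacolato)diboron, CC1(C)OB(OC1(C)C)B1OC(C)(C)C(C)(C)O1
Why: Iridium-catalysed C–H borylation (Ishiyama–Miyaura–Hartwig) is sterically controlled: every C–H of ring A and the C3/C5–H of ring B has an ortho substituent, so only the ring B C–H para to the ether oxygen reacts, and the C–Br bond is untouched.

Step 6
Reactants: 8 the bromo boronate from step 5; 9 7-bromohept-1-ene (1.5 equiv)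
Product: 11 2-{4-[3-(hept-6-en-1-yl)-5-(triisopropylsilyloxy)phenoxy]-3,5-bis(triisopropylsilyloxy)phenyl}-4,4,5,5-tetramethyl-1,3,2-dioxaborolane, via hept-6-en-1-ylzinc bromide 10 (not isolated)
Conditions: 9, Zn dust (activated), LiCl, THF, 50 °C; then 8, Pd(OAc)2 (2 mol %), SPhos (4 mol %), THF, rt → 40 °C
Reagents that add atoms: none
Why: Knochel LiCl-assisted zinc insertion then Negishi cross-coupling: the primary alkylzinc transmetalates to palladium without base, so the C–Br bond couples while the pinacol boronate, which needs base activation, stays intact.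

Step 7
Reactants: 2 non-8-en-1-yl N,N-di(propan-2-yl)carbamate (1.4 equiv); 11 the heptenyl aryl boronate from step 6
Product: 15 (R)-1-{4-[3-(hept-6-en-1-yl)-5-(triisopropylsilyloxy)phenoxy]-3,5-bis(triisopropylsilyloxy)phenyl}non-8-en-1-ol, via lithiated carbamate 12 (not isolated), via lithium boronate complex 13 (not isolated), via benzylic boronic ester 14 (not isolated)
Conditions: 2, (−)-sparteine (1.4 equiv), s-BuLi (1.3 equiv), Et2O, −78 °C, 5 h; 11, −78 °C, 1 h; MgBr2·OEt2, reflux, 16 h; then 2 M NaOH, 30% H2O2, THF, 0 °C, 30 min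
Reagents that add atoms: hydrogen peroxide, OO
Why: Hoppe–Aggarwal lithiation–borylation: s-BuLi/(−)-sparteine removes the pro-S proton of 2 to give the configurationally stable α-oxy carbanion (S)-12, a reversed-polarity (carbenoid) form of the normally electrophilic carbinol carbon, which adds to boron of 11 with retention to give 13; anti-periplanar 1,2-migration of the aryl group with loss of carbamate (inversion, MgBr2-assisted) joins the two formerly metal-bearing carbons as (R)-14, and stereoretentive C–B oxidation gives (R)-15 (expected er about 97:3).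

Step 8
Reactants: 15 the (R)-diene alcohol from step 7
Product: 16 tris-O-triisopropylsilyl derivative of the target [(R)-carbinol; (E)-C8′=C9′; 22-membered ring]
Conditions: second-generation Grubbs catalyst RuCl2(=CHPh)(H2IMes)(PCy3) (10 mol %), CH2Cl2 (1 mM), 40 °C, 12 h; AgNO3–SiO2 chromatography
Reagents that add atoms: none
Why: Ring-closing olefin metathesis at high dilution releases ethene; the 22-membered ring is unstrained, so secondary metathesis equilibrates towards the (E)-alkene (about 4–6:1 expected), and the minor (Z)-isomer is removed on AgNO3-impregnated silica.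

Step 9
Reactants: 16 tris-O-triisopropylsilyl derivative of the target
Product: 17 target
Conditions: Bu4NF (3.6 equiv), AcOH (3.6 equiv), THF, 0 °C → rt
Reagents that add atoms: none
Why: Fluoride-driven Si–O cleavage of the three aryl silyl ethers, buffered with AcOH, leaves the benzylic stereocentre, the (E)-alkene and the diaryl ether untouched.

## Compound list

1 | non-8-en-1-ol | C=CCCCCCCCO | starting material
2 | non-8-en-1-yl N,N-di(propan-2-yl)carbamate | C=CCCCCCCCOC(=O)N(C(C)C)C(C)C | intermediate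
3 | 2,6-dimethoxyphenol | COc1cccc(OC)c1O | starting material
4 | 1,3-dibromo-5-methoxybenzene | COc1cc(Br)cc(Br)c1 | starting material
5 | 2-(3-bromo-5-methoxyphenoxy)-1,3-dimethoxybenzene | COc1cc(Br)cc(Oc2c(OC)cccc2OC)c1 | intermediate
6 | 2-(3-bromo-5-hydroxyphenoxy)benzene-1,3-diol | Oc1cc(Br)cc(Oc2c(O)cccc2O)c1 | intermediate
7 | 1-bromo-3-[2,6-bis(triisopropylsilyloxy)phenoxy]-5-(triisopropylsilyloxy)benzene | CC(C)[Si](C(C)C)(C(C)C)Oc1cc(Br)cc(Oc2c(O[Si](C(C)C)(C(C)C)C(C)C)cccc2O[Si](C(C)C)(C(C)C)C(C)C)c1 | intermediate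
8 | 2-{4-[3-bromo-5-(triisopropylsilyloxy)phenoxy]-3,5-bis(triisopropylsilyloxy)phenyl}-4,4,5,5-tetramethyl-1,3,2-dioxaborolane (Bpin on ring B, para to the ether oxygen) | CC(C)[Si](C(C)C)(C(C)C)Oc1cc(Br)cc(Oc2c(O[Si](C(C)C)(C(C)C)C(C)C)cc(B3OC(C)(C)C(C)(C)O3)cc2O[Si](C(C)C)(C(C)C)C(C)C)c1 | intermediate
9 | 7-bromohept-1-ene | C=CCCCCCBr | starting material
10 | hept-6-en-1-ylzinc bromide | C=CCCCCC[Zn]Br | intermediate
11 | 2-{4-[3-(hept-6-en-1-yl)-5-(triisopropylsilyloxy)phenoxy]-3,5-bis(triisopropylsilyloxy)phenyl}-4,4,5,5-tetramethyl-1,3,2-dioxaborolane | C=CCCCCCc1cc(O[Si](C(C)C)(C(C)C)C(C)C)cc(Oc2c(O[Si](C(C)C)(C(C)C)C(C)C)cc(B3OC(C)(C)C(C)(C)O3)cc2O[Si](C(C)C)(C(C)C)C(C)C)c1 | intermediate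
12 | (S)-1-lithionon-8-en-1-yl N,N-di(propan-2-yl)carbamate, as its (−)-sparteine complex | [Li][C@@H](CCCCCCC=C)OC(=O)N(C(C)C)C(C)C | intermediate
13 | lithium boronate (ate) complex of 12 and 11, (S) at the carbamate-bearing carbon | [Li+].C=CCCCCCC[C@@H](OC(=O)N(C(C)C)C(C)C)[B-]1(OC(C)(C)C(C)(C)O1)c1cc(O[Si](C(C)C)(C(C)C)C(C)C)c(Oc2cc(CCCCCC=C)cc(O[Si](C(C)C)(C(C)C)C(C)C)c2)c(O[Si](C(C)C)(C(C)C)C(C)C)c1 | intermediate
14 | (R)-secondary benzylic pinacol boronic ester (Bpin on C1′ in place of OH of 15) | C=CCCCCCC[C@@H](B1OC(C)(C)C(C)(C)O1)c1cc(O[Si](C(C)C)(C(C)C)C(C)C)c(Oc2cc(CCCCCC=C)cc(O[Si](C(C)C)(C(C)C)C(C)C)c2)c(O[Si](C(C)C)(C(C)C)C(C)C)c1 | intermediate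
15 | (R)-1-{4-[3-(hept-6-en-1-yl)-5-(triisopropylsilyloxy)phenoxy]-3,5-bis(triisopropylsilyloxy)phenyl}non-8-en-1-ol | C=CCCCCCC[C@@H](O)c1cc(O[Si](C(C)C)(C(C)C)C(C)C)c(Oc2cc(CCCCCC=C)cc(O[Si](C(C)C)(C(C)C)C(C)C)c2)c(O[Si](C(C)C)(C(C)C)C(C)C)c1 | intermediate
16 | tris-O-triisopropylsilyl derivative of the target, (R)-carbinol, (E)-alkene | CC(C)[Si](C(C)C)(C(C)C)Oc1cc2cc(c1)Oc1c(O[Si](C(C)C)(C(C)C)C(C)C)cc(cc1O[Si](C(C)C)(C(C)C)C(C)C)[C@H](O)CCCCCC/C=C/CCCCC2 | intermediate
17 | target | Oc1cc2cc(c1)Oc1c(O)cc(cc1O)[C@H](O)CCCCCC/C=C/CCCCC2 | target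

## Step count and risks

Total steps: 9. Longest linear sequence: 8 (steps 2–9 from 3 and 4); step 1 is a one-step side branch.

Most likely to fail:

Step 8 (alkene geometry in the ring closure). RCM in a 22-membered ring gives an E/Z mixture, and the isomers may be hard to separate. The fallback secures the geometry after ring closure instead of during it. The unseparated product of step 8, that is 16 together with the (Z)-isomer of 16 F1, is stirred under ethene (5 atm) in THF at 35 °C with the cyclometalated nitrato ruthenium catalyst Ru(κ2-O2NO)(=CH-C6H4-2-OiPr)(κ2-C,C-NHC), where NHC is N-adamantyl-N′-mesitylimidazolin-2-ylidene metalated at adamantyl. This Z-selective ethenolysis ring-opens only F1, back to diene 15, and leaves 16 untouched. Diene 15, with two terminal alkenes, is held back on AgNO3–silica and is sent through step 8 again. The fallback sets out from 15 and comes back at 16.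

Step 7 (key lithiation–borylation). The 1,2-migration of the bulky, electron-rich aryl boronate may be incomplete, or the er may erode. The fallback makes the same C1′–aryl bond as a ketone and sets the stereocentre by reduction. Alcohol 1 is oxidised (TEMPO cat., PhI(OAc)2, MeCN/H2O) to non-8-enoic acid F2, which (COCl)2 with cat. DMF in CH2Cl2 turns into non-8-enoyl chloride F3. Acylative Suzuki–Miyaura coupling of F3 with boronate 11 (Pd(PPh3)4, K3PO4, toluene, 80 °C) gives 1-{4-[3-(hept-6-en-1-yl)-5-(triisopropylsilyloxy)phenoxy]-3,5-bis(triisopropylsilyloxy)phenyl}non-8-en-1-one F4. Noyori asymmetric transfer hydrogenation of F4 (RuCl(p-cymene)[(R,R)-TsDPEN], HCO2H/Et3N, rt) gives the (R)-alcohol without touching the terminal alkenes. The fallback sets out from 1 and 11 and comes back at 15.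

Step 2 (hindered phenol, statistical mono-arylation of a dibromide). The fallback replaces the aryl halide electrophile by an aryl boron partner in an oxidative coupling. Phenol 3 is coupled with (3-bromo-5-methoxyphenyl)boronic acid F5 under Chan–Lam–Evans conditions (Cu(OAc)2, pyridine, 4 Å molecular sieves, CH2Cl2, air, rt). Only the C–B bond reacts, so the C–Br bond is kept and no excess reagent is needed. The fallback sets out from 3 and comes back at 5.

## Further compounds

F1 | step 8 | (Z)-isomer of 16 [(R)-carbinol] | CC(C)[Si](C(C)C)(C(C)C)Oc1cc2cc(c1)Oc1c(O[Si](C(C)C)(C(C)C)C(C)C)cc(cc1O[Si](C(C)C)(C(C)C)C(C)C)[C@H](O)CCCCCC/C=C\CCCCC2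
F2 | step 7 | non-8-enoic acid | C=CCCCCCCC(=O)O
F3 | step 7 | non-8-enoyl chloride | C=CCCCCCCC(=O)Cl
F4 | step 7 | 1-{4-[3-(hept-6-en-1-yl)-5-(triisopropylsilyloxy)phenoxy]-3,5-bis(triisopropylsilyloxy)phenyl}non-8-en-1-one | C=CCCCCCCC(=O)c1cc(O[Si](C(C)C)(C(C)C)C(C)C)c(Oc2cc(CCCCCC=C)cc(O[Si](C(C)C)(C(C)C)C(C)C)c2)c(O[Si](C(C)C)(C(C)C)C(C)C)c1
F5 | step 2 | (3-bromo-5-methoxyphenyl)boronic acid | COc1cc(Br)cc(B(O)O)c1
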